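## Analysis of the target

Atom numbering used throughout: C1 is the ester carbonyl, C2 its CH2, C3–C6 are the four ring carbons (the two ring oxygens lie between C3 and C6), C7–C12 is the side chain on C6, and the phenyl group sits on C12.

- The target 24 is a monocyclic 1,2-dioxane. C3 carries the CH2CO2Me arm, C4 a methyl group, and C6 a methyl group plus a (2E,4E)-2-methyl-6-phenylhexa-2,4-dienyl chain.
- There are three stereocentres: C3 (S), C4 (R) and C6 (R). C3 and C4 are trans; in the chair both their substituents and the C6 chain are equatorial and the C6 methyl is axial.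
- C6 is a fully substituted, peroxide-bearing carbon whose two CH2 arms differ only further out, and it stands 1,3 to C4, so it is hard to control.
- Sensitive groups are the O–O bond (reductants, phosphines, low-valent metals, ionising acid), the β-peroxy ester (base can open the ring through the C2 enolate or the C3 hydrogen), and the diene with its doubly activated C12 methylene.
- The difficulty is to make two C–O bonds of a peroxide, one of them at a quaternary stereocentre, and to keep the diene away from the chemistry that does so.
- The feature on which the plan rests: C3 bears a peroxide oxygen and its neighbour C2 bears the carbonyl carbon C1. This is the pattern left when an oxygen and an acyl group add across a terminal C2=C3 alkene.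

## Retrosynthetic reasoning

**C9–C10 (diene).** The diene of 24 is cut between C9 and C10, giving alkenyl iodide 22 and boronic acid 23. The cut is made here because the conjugated diene is the best ligand in the molecule for an electrophilic metal and the easiest radical acceptor, so it must not be present when the ring is made. Both alkene geometries are fixed in the partners, and the forward Suzuki–Miyaura coupling only has to join two sp2 carbons with retention under conditions that spare the O–O bond.

**C9–I to C9–Si.** Iodide 22 is traced to vinylsilane 21. A carbon–iodine bond would be attacked by the zerovalent palladium that appears in every turnover of the ring-forming step, whereas a trisubstituted vinylsilane is inert to it and is also a poor alkene ligand. The forward iododesilylation must keep the E geometry.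

**C3–O and C1–C2 (key disconnection).** In 21 the ring bond C3–O and the bond C1–C2 are cut together, which leads to hydroperoxide 20 with a C2=C3 vinyl group. C1 is then delivered by carbonylation and the methoxy group by the alcohol solvent. Cutting here removes the ring, the ester arm and the C3 stereocentre in one operation and leaves a precursor whose only stereocentres are C4 and C6. The forward step must add the peroxide oxygen to C3 in the 6-exo sense, trap the C2–palladium bond with CO before it decays, and set C3 trans to the C4 methyl.

**C2=C3 and the hydroperoxide proton.** Hydroperoxide 20 is taken back to its silyl peroxide 19, the vinyl group of 19 to aldehyde 18 by methylenation, and 18 to alcohol 17. The vinyl group is introduced after the peroxide so that the oxygenation step meets only one reactive alkene.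

**C6–O.** The C6–O bond of 17 is cut to give the 1,1-disubstituted alkene 16, to be oxygenated by cobalt-catalysed aerobic peroxysilylation. Acid perhydrolysis of a tertiary alcohol was not used because an ionising acid would protodesilylate the vinylsilane and ionise a homoallylic centre, and it would be equally unselective. The radical route is neutral and regioselective for C6, but it gives both C6 epimers, which have to be separated.

**C6–C7.** The skipped diene 16 is cut at C6–C7 into the alkenylzinc 14 (from bromide 12) and allylic bromide 6. An alkenyl–allyl coupling joins the alkenyl carbon to the CH2 end of the allyl unit and keeps the vinylsilane geometry.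

**C4–C5.** Bromide 12 goes back through alcohol 11 to imide 10, which is cut at C4–C5 into propionimide 7 and dibromide 8. The auxiliary-controlled alkylation sets C4, and 8 brings C5, C6 and the future C6 methyl carbon in one piece.

**Vinylsilane fragment.** Bromide 6 comes from alcohol 5, this from iodide 3, and 3 from alkyne 1 by syn-carbometalation, which fixes the methyl group on C8 and the E geometry.

## Alternatives that were turned down

**Alternative 1:** The ring is cut at C3–O and the arm at C2–C3, which leads back to aldehyde A2 carrying the C6 silyl peroxide and the vinyl iodide.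
- Forward key step: ZnCl2 would join A2 to a thiopyridyl silyl ketene acetal in an aldol–lactonisation to give β-lactone A3. The peroxide oxygen would then displace the lactone oxygen at C3 from the rear to give acid A1, one esterification away from 22.
- For: C3 is set by a stereospecific displacement, no transition metal meets the peroxide at ring closure, and a vinyl iodide can be carried from the start.
- Against: the correct C3 configuration depends on Felkin-type facial selectivity of an acetate-type nucleophile on an α-methyl aldehyde, which is usually modest. A silylated peroxide is a weak nucleophile, and attack at the lactone carbonyl (a seven-membered perester) competes with attack at C3. A zinc Lewis acid next to a tertiary peroxide invites ionisation at C6.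
- Comparison: A2 needs the same C6 peroxide as the chosen route, so nothing is gained at C6. Alternative 1 is stronger in that its ring closure is stereospecific. The chosen route sets C3 in one event under neutral conditions, delivers the methyl ester directly, and is one step shorter after the peroxide is in place.

**Alternative 2:** The C6–O bond is cut and C6, C7 and C8 are folded back into a cyclopropane, giving precursor A5 with a secondary hydroperoxide at C3 and an allylic carbinol at C9.
- Forward key step: acid would ionise C9, and as the cyclopropane opens to the C8=C9 alkene the hydroperoxide would attack C6 opposite the breaking C6–C8 bond, giving A4 with the whole diene in place.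
- For: this is the one proposal that sets C6 stereospecifically, and here it is clearly stronger than the chosen route, which separates epimers. It also needs no late cross-coupling.
- Against: A5 has two adjacent quaternary cyclopropane carbons and would be long to make. A weak nucleophile must attack a quaternary carbon in competition with capture of the delocalised cation at C9 or C11, elimination, and acid-induced peroxide rearrangement. The C8=C9 geometry depends on the conformer that ionises. Afterwards CH2CH2OSi must be turned into CH2CO2Me in three or four steps next to a diene and a peroxide.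
- Comparison: the chosen route gives up control at C6 but is much shorter, and its single unproven event is mechanistically simple.

**Alternative 3:** Both ring C–O bonds are cut and C3 is joined to C6, giving cyclobutanol A7.
- Forward key step: Co(acac)2 and O2 would turn the hydroxyl of A7 into an oxygen radical. The C3–C6 bond would break to a C3 ketone and a tertiary C6 radical, and O2 capture followed by addition of the peroxy group to the ketone would give dioxanol A6.
- For: two C–O bonds form in one aerobic step, no acyclic hydroperoxide is handled, and the reaction class is known for cyclobutanols. On these points it is stronger than the chosen route.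
- Against: C6 passes through a planar radical, so it is no better at C6. Ring opening must choose the C3–C6 bond over C3–C4 and over loss of the stabilised CH2CO2Me radical. A6 is a β-keto-ester hemiketal in equilibrium with its open form, and its C3 hydroxyl must still be removed reductively through a peroxycarbenium ion, which is where C3 would be set. A7, with two quaternary ring carbons, is itself a long synthesis.
- Comparison: the chosen route sets C3 and installs the ester in the ring-forming step and reaches its precursor in fewer steps.

Key step: step 12

## Remarks on the chemistry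

- Compounds 7, 8 and 23 are taken as commercial.
- IUPAC names of intermediates use their own locants; the target's C6 is C4 of the heptene and octadiene intermediates.
- C6 is formed through a planar radical in step 8. Compounds 17–19 are therefore handled as the pair of C6 epimers (that centre is left undefined in their SMILES), and 20 is obtained as one isomer by separation in step 11.

## Route

Step 1
Reactants: 1 prop-2-yn-1-ol
Product: 3 (E)-3-iodo-2-methylprop-2-en-1-ol, via alkenylalane 2 (not isolated)
Conditions: AlMe3 (3 equiv), Cp2ZrCl2 (0.25 equiv), CH2Cl2, 0 °C to rt; then I2, THF, −30 to 0 °C; aq. K2CO3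
Reagents that add atoms: trimethylaluminium, C[Al](C)C; iodine, II
Why: Zirconium-catalysed carboalumination (Negishi) adds methyl and aluminium syn across the alkyne with methyl on the internal carbon, and iodinolysis of the C–Al bond with retention gives the E-iodide.

Step 2
Reactants: 3 (E)-3-iodo-2-methylprop-2-en-1-ol
Product: 5 (E)-2-methyl-3-trimethylsilylprop-2-en-1-ol, via bis-silyl compound 4 (not isolated)
Conditions: t-BuLi (3.1 equiv), Et2O, −78 °C; Me3SiCl (excess), −78 °C to rt; then K2CO3, MeOH, rt
Reagents that add atoms: chlorotrimethylsilane, C[Si](C)(C)Cl
Why: Iodine–lithium exchange on the lithium alkoxide proceeds with retention of alkene geometry and the alkenyllithium is silylated on carbon; the O-silyl group of 4 is removed by mild methanolysis.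

Step 3
Reactants: 5 (E)-2-methyl-3-trimethylsilylprop-2-en-1-ol
Product: 6 [(E)-3-bromo-2-methylprop-1-enyl]trimethylsilane
Conditions: CBr4, PPh3, CH2Cl2, 0 °C
Reagents that add atoms: tetrabromomethane, BrC(Br)(Br)Br
Why: Appel bromination under neutral conditions converts the primary allylic alcohol to the bromide without allylic transposition and without touching the acid-sensitive vinylsilane.

Step 4
Reactants: 7 (4S)-4-benzyl-3-propanoyl-1,3-oxazolidin-2-one; 8 2,3-dibromoprop-1-ene
Product: 10 (4S)-4-benzyl-3-[(2R)-4-bromo-2-methylpent-4-enoyl]-1,3-oxazolidin-2-one, via sodium enolate 9 (not isolated)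
Conditions: NaN(SiMe3)2, THF, −78 °C; then 8, −78 to −45 °C
Reagents that add atoms: none
Why: Evans asymmetric alkylation: the chelated Z-enolate 9 is alkylated by the allylic bromide on the face away from the benzyl group, which sets the methyl-bearing centre (C4 of the target) as R.

Step 5
Reactants: 10 (4S)-4-benzyl-3-[(2R)-4-bromo-2-methylpent-4-enoyl]-1,3-oxazolidin-2-one
Product: 11 (2R)-4-bromo-2-methylpent-4-en-1-ol
Conditions: LiBH4, MeOH (1 equiv), Et2O, 0 °C
Reagents that add atoms: none
Why: Reductive cleavage of the N-acyloxazolidinone by LiBH4 at the exocyclic carbonyl releases the primary alcohol and the recoverable auxiliary without epimerisation or attack on the alkenyl bromide.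

Step 6
Reactants: 11 (2R)-4-bromo-2-methylpent-4-en-1-ol
Product: 12 [(2R)-4-bromo-2-methylpent-4-enoxy]triethylsilane
Conditions: Et3SiCl, imidazole, CH2Cl2, 0 °C
Reagents that add atoms: chlorotriethylsilane, CC[Si](Cl)(CC)CC
Why: Standard silylation; the triethylsilyl ether masks the hydroxyl during halogen–lithium exchange and is labile enough to be removed in the work-up of step 7.

Step 7
Reactants: 12 [(2R)-4-bromo-2-methylpent-4-enoxy]triethylsilane; 6 [(E)-3-bromo-2-methylprop-1-enyl]trimethylsilane
Product: 16 (2R,6E)-2,6-dimethyl-4-methylidene-7-trimethylsilylhept-6-en-1-ol, via alkenyllithium 13 (not isolated), via alkenylzinc bromide 14 (not isolated), via silyl ether 15 (not isolated)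
Conditions: t-BuLi (2.05 equiv), Et2O, −78 °C; ZnBr2, THF, −78 to 0 °C; 6, Pd(PPh3)4 (3 mol %), THF, 0 °C to rt; then PPTS, MeOH, rt
Reagents that add atoms: none
Why: Bromine–lithium exchange and transmetalation give alkenylzinc 14, which couples with the allylic bromide under zerovalent palladium (Negishi alkenyl–allyl coupling) at the unsubstituted CH2 terminus of the allyl unit with the E geometry of 6 retained. Brief acid methanolysis then frees the alcohol.

Step 8
Reactants: 16 (2R,6E)-2,6-dimethyl-4-methylidene-7-trimethylsilylhept-6-en-1-ol
Product: 17 (2R,6E)-2,4,6-trimethyl-4-triethylsilylperoxy-7-trimethylsilylhept-6-en-1-ol (both C4 epimers)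
Conditions: Co(thd)2 (10 mol %; thd = 2,2,6,6-tetramethylheptane-3,5-dionate), O2 (1 atm), Et3SiH (2 equiv), ClCH2CH2Cl, rt
Reagents that add atoms: dioxygen, O=O; triethylsilane, CC[SiH](CC)CC
Why: Mukaiyama–Isayama peroxysilylation: a cobalt hydride transfers a hydrogen atom to the CH2 terminus of the 1,1-disubstituted alkene, the tertiary C6 radical captures O2 and the peroxide is silylated. The trisubstituted, silyl-shielded alkene should react much more slowly and a free hydroxyl is tolerated. The planar radical is captured from both faces, so both C6 epimers are expected and are carried on together.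

Step 9
Reactants: 17 (2R,6E)-2,4,6-trimethyl-4-triethylsilylperoxy-7-trimethylsilylhept-6-en-1-ol (both C4 epimers)
Product: 18 (2R,6E)-2,4,6-trimethyl-4-triethylsilylperoxy-7-trimethylsilylhept-6-enal (both C4 epimers)
Conditions: Dess–Martin periodinane, NaHCO3, CH2Cl2, 0 °C to rt
Reagents that add atoms: none
Why: Dess–Martin oxidation under buffered, non-basic conditions should give the α-methyl aldehyde without epimerisation and leave the silyl peroxide and the vinylsilane untouched.

Step 10
Reactants: 18 (2R,6E)-2,4,6-trimethyl-4-triethylsilylperoxy-7-trimethylsilylhept-6-enal (both C4 epimers)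
Product: 19 triethyl-[(1E,6R)-2,4,6-trimethyl-1-trimethylsilylocta-1,7-dien-4-yl]peroxysilane (both C4 epimers)
Conditions: Ph3PCH3Br (1.3 equiv), KN(SiMe3)2 (1.2 equiv), THF, 0 °C; then 18, −78 to 0 °C
Reagents that add atoms: methyltriphenylphosphonium bromide, C[P+](c1ccccc1)(c1ccccc1)c1ccccc1.[Br-]
Why: Wittig methylenation with a small excess of ylide at low temperature converts the aldehyde into the C2=C3 vinyl group; a hindered tertiary silyl peroxide should tolerate the ylide under these conditions and the α-stereocentre is not expected to epimerise.

Step 11
Reactants: 19 triethyl-[(1E,6R)-2,4,6-trimethyl-1-trimethylsilylocta-1,7-dien-4-yl]peroxysilane (both C4 epimers)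
Product: 20 [(1E,4R,6R)-4-hydroperoxy-2,4,6-trimethylocta-1,7-dienyl]trimethylsilane
Conditions: Bu4NF, AcOH, THF, 0 °C; preparative HPLC on silica to separate the two epimers at the hydroperoxide carbon
Reagents that add atoms: none
Why: Buffered fluoride cleaves the O–Si bond of the silyl peroxide while the vinyl C–Si bond is inert. The two epimers, which differ in the 1,3-relationship of a hydrogen-bonding group and a methyl branch, are then separated, so that C6 of the target is obtained as R by separation and not by selectivity.

Step 12
Reactants: 20 [(1E,4R,6R)-4-hydroperoxy-2,4,6-trimethylocta-1,7-dienyl]trimethylsilane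
Product: 21 methyl 2-[(3S,4R,6R)-4,6-dimethyl-6-[(E)-2-methyl-3-trimethylsilylprop-2-enyl]-1,2-dioxan-3-yl]acetate
Conditions: PdCl2(MeCN)2 (10 mol %), 1,4-benzoquinone (2 equiv), CO (1 atm), MeOH, 0 °C to rt
Reagents that add atoms: carbon monoxide, [C-]#[O+]; methanol, CO
Why: Proposed new method: divalent palladium should bind the monosubstituted C2=C3 alkene and the hydroperoxide oxygen should add to C3, leaving a primary alkylpalladium at C2 that inserts CO in the CO-saturated solution before it can lose the C3 hydrogen; methanolysis of the acylpalladium releases ester 21 and benzoquinone returns the zerovalent palladium to the divalent state. The closest known reaction types are the cyclisation of unsaturated tertiary hydroperoxides to 1,2-dioxanes with Pd(OAc)2 and the alkoxypalladation–methoxycarbonylation of hydroxy alkenes to tetrahydropyranyl acetates; their combination on a hydroperoxide is what is new. The one ring formed, the 1,2-dioxane, closes in the 6-exo-trig mode. The one new stereocentre, C3, is controlled by the C4 methyl group through a chair-like transition state in which that methyl, the complexed alkene and the C6 chain are equatorial and the C6 methyl is axial, which leads to the 3,4-trans (3S) product. C4 and C6 enter with fixed configuration and are not touched. The step needs site selectivity between two alkenes, which the substrate secures because the other one is a trisubstituted, silyl-shielded vinylsilane that binds palladium poorly and offers no carbon–halogen bond to transient zerovalent palladium. It also needs the peroxide to act as a nucleophile and not be destroyed, which is helped by the tertiary C6 (no α-hydrogen for base- or metal-induced fragmentation) and by the absence of phosphines and strong base.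

Step 13
Reactants: 21 methyl 2-[(3S,4R,6R)-4,6-dimethyl-6-[(E)-2-methyl-3-trimethylsilylprop-2-enyl]-1,2-dioxan-3-yl]acetate
Product: 22 methyl 2-[(3S,4R,6R)-6-[(E)-3-iodo-2-methylprop-2-enyl]-4,6-dimethyl-1,2-dioxan-3-yl]acetate
Conditions: N-iodosuccinimide (1.5 equiv), (CF3)2CHOH, 0 °C
Reagents that add atoms: N-iodosuccinimide, O=C1CCC(=O)N1I
Why: Iododesilylation: ipso attack of iodonium gives a β-silyl cation that loses silicon faster than it rotates in the strongly ionising, weakly nucleophilic fluoroalcohol, so the E geometry should be retained; the peroxide and the ester are inert to the reagent.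

Step 14
Reactants: 22 methyl 2-[(3S,4R,6R)-6-[(E)-3-iodo-2-methylprop-2-enyl]-4,6-dimethyl-1,2-dioxan-3-yl]acetate; 23 [(E)-3-phenylprop-1-enyl]boronic acid
Product: 24 methyl 2-[(3S,4R,6R)-4,6-dimethyl-6-[(2E,4E)-2-methyl-6-phenylhexa-2,4-dienyl]-1,2-dioxan-3-yl]acetate
Conditions: PdCl2(dppf) (5 mol %; dppf = 1,1'-bis(diphenylphosphino)ferrocene), AsPh3 (10 mol %), K3PO4 (aq.), THF, rt, degassed
Reagents that add atoms: none
Why: Suzuki–Miyaura coupling of the alkenyl iodide with the alkenylboronic acid proceeds with retention at both alkenes and gives the (2E,4E)-diene; an arsine co-ligand, a mild phosphate base and room temperature are chosen to spare the O–O bond and the base-sensitive β-peroxy ester.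

## Compound list

1 | prop-2-yn-1-ol | C#CCO | starting material
2 | dimethyl-[(E)-3-(dimethylalumanyloxy)-2-methylprop-1-enyl]alumane | C/C(CO[Al](C)C)=C\[Al](C)C | intermediate (not isolated)
3 | (E)-3-iodo-2-methylprop-2-en-1-ol | C/C(CO)=C\I | intermediate
4 | trimethyl-[(E)-2-methyl-3-trimethylsilyloxyprop-1-enyl]silane | C/C(CO[Si](C)(C)C)=C\[Si](C)(C)C | intermediate (not isolated)
5 | (E)-2-methyl-3-trimethylsilylprop-2-en-1-ol | C/C(CO)=C\[Si](C)(C)C | intermediate
6 | [(E)-3-bromo-2-methylprop-1-enyl]trimethylsilane | C/C(CBr)=C\[Si](C)(C)C | intermediate
7 | (4S)-4-benzyl-3-propanoyl-1,3-oxazolidin-2-one | CCC(=O)N1[C@@H](Cc2ccccc2)COC1=O | starting material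
8 | 2,3-dibromoprop-1-ene | C=C(Br)CBr | starting material
9 | sodium (Z)-1-[(4S)-4-benzyl-2-oxo-1,3-oxazolidin-3-yl]prop-1-en-1-olate | C/C=C(\[O-])N1[C@@H](Cc2ccccc2)COC1=O.[Na+] | intermediate (not isolated)
10 | (4S)-4-benzyl-3-[(2R)-4-bromo-2-methylpent-4-enoyl]-1,3-oxazolidin-2-one | C=C(Br)C[C@@H](C)C(=O)N1[C@@H](Cc2ccccc2)COC1=O | intermediate
11 | (2R)-4-bromo-2-methylpent-4-en-1-ol | OC[C@H](C)CC(Br)=C | intermediate
12 | [(2R)-4-bromo-2-methylpent-4-enoxy]triethylsilane | CC[Si](CC)(CC)OC[C@H](C)CC(Br)=C | intermediate
13 | [(4R)-4-methyl-5-triethylsilyloxypent-1-en-2-yl]lithium | CC[Si](CC)(CC)OC[C@H](C)CC([Li])=C | intermediate (not isolated)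
14 | bromo-[(4R)-4-methyl-5-triethylsilyloxypent-1-en-2-yl]zinc | CC[Si](CC)(CC)OC[C@H](C)CC([Zn]Br)=C | intermediate (not isolated)
15 | triethyl-[(2R,6E)-2,6-dimethyl-4-methylidene-7-trimethylsilylhept-6-enoxy]silane | CC[Si](CC)(CC)OC[C@H](C)CC(=C)C/C(C)=C/[Si](C)(C)C | intermediate (not isolated)
16 | (2R,6E)-2,6-dimethyl-4-methylidene-7-trimethylsilylhept-6-en-1-ol | OC[C@H](C)CC(=C)C/C(C)=C/[Si](C)(C)C | intermediate
17 | (2R,6E)-2,4,6-trimethyl-4-triethylsilylperoxy-7-trimethylsilylhept-6-en-1-ol (both C4 epimers) | OC[C@H](C)CC(C)(OO[Si](CC)(CC)CC)C/C(C)=C/[Si](C)(C)C | intermediate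
18 | (2R,6E)-2,4,6-trimethyl-4-triethylsilylperoxy-7-trimethylsilylhept-6-enal (both C4 epimers) | O=C[C@H](C)CC(C)(OO[Si](CC)(CC)CC)C/C(C)=C/[Si](C)(C)C | intermediate
19 | triethyl-[(1E,6R)-2,4,6-trimethyl-1-trimethylsilylocta-1,7-dien-4-yl]peroxysilane (both C4 epimers) | C=C[C@H](C)CC(C)(OO[Si](CC)(CC)CC)C/C(C)=C/[Si](C)(C)C | intermediate
20 | [(1E,4R,6R)-4-hydroperoxy-2,4,6-trimethylocta-1,7-dienyl]trimethylsilane | C=C[C@H](C)C[C@@](C)(OO)C/C(C)=C/[Si](C)(C)C | intermediate
21 | methyl 2-[(3S,4R,6R)-4,6-dimethyl-6-[(E)-2-methyl-3-trimethylsilylprop-2-enyl]-1,2-dioxan-3-yl]acetate | COC(=O)C[C@@H]1OO[C@@](C)(C/C(C)=C/[Si](C)(C)C)C[C@H]1C | intermediate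
22 | methyl 2-[(3S,4R,6R)-6-[(E)-3-iodo-2-methylprop-2-enyl]-4,6-dimethyl-1,2-dioxan-3-yl]acetate | COC(=O)C[C@@H]1OO[C@@](C)(C/C(C)=C/I)C[C@H]1C | intermediate
23 | [(E)-3-phenylprop-1-enyl]boronic acid | OB(O)/C=C/Cc1ccccc1 | starting material
24 | methyl 2-[(3S,4R,6R)-4,6-dimethyl-6-[(2E,4E)-2-methyl-6-phenylhexa-2,4-dienyl]-1,2-dioxan-3-yl]acetate | COC(=O)C[C@@H]1OO[C@@](C)(C/C(C)=C/C=C/Cc2ccccc2)C[C@H]1C | target

## Step count and least certain steps

Total step count: 14. Longest linear sequence: 11 steps (7 to 24, steps 4–14; the branch from 1 through 6 to 24, steps 1–3 and 7–14, is equally long).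

**Step 12 (key step, proposed new method).** Several processes can divert the β-peroxyalkylpalladium intermediate or the substrate:
- heterolysis of the O–O bond with hydride shift in the alkylpalladium, a Wacker-type collapse to a C3 methyl ketone, before CO inserts;
- reduction of the hydroperoxide by zerovalent palladium in competition with benzoquinone, which would use substrate as the oxidant;
- β-hydride elimination from C3;
- weak facial discrimination at C3, since only one 1,3-diaxial contact separates the two chairs;
- slow silicon-to-palladium exchange at the vinylsilane.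

The fallback uses known chemistry and sets out from aldehyde 18. A Horner–Wadsworth–Emmons reaction with trimethyl phosphonoacetate (LiCl, i-Pr2NEt, MeCN) should give methyl (2E,4R,8E)-4,6,8-trimethyl-6-triethylsilylperoxy-9-trimethylsilylnona-2,8-dienoate F1 as its two C6 epimers. Buffered fluoride and separation of the epimers would give methyl (2E,4R,6R,8E)-6-hydroperoxy-4,6,8-trimethyl-9-trimethylsilylnona-2,8-dienoate F2. Catalytic Et2NH in CF3CH2OH should then close the ring by intramolecular 6-exo-trig peroxy-Michael addition, which is reversible and should favour the all-equatorial 3,4-trans product. The route is rejoined at 21.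

**Step 8.** Oxygen capture by the planar C6 radical has no facial preference, so the two C6 epimers should form in similar amounts and may not separate while the chain is acyclic. Minor competing processes are hydrogen-atom transfer to the vinylsilane and reduction of the peroxyl intermediate to the tertiary alcohol. The fallback moves the stereochemical sorting from acyclic epimers to ring diastereomers. It sets out from the epimer mixture 19, which is desilylated without separation to give 20 together with [(1E,4S,6R)-4-hydroperoxy-2,4,6-trimethylocta-1,7-dienyl]trimethylsilane F3. Both are cyclised under the conditions of step 12 to 21 and methyl 2-[(3S,4R,6S)-4,6-dimethyl-6-[(E)-2-methyl-3-trimethylsilylprop-2-enyl]-1,2-dioxan-3-yl]acetate F4. These differ in which C6 substituent is axial and should separate on silica. The route is rejoined at 21.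

**Step 10.** The ylide may attack the silyl peroxide at silicon or at the O–O bond, and the α-methyl aldehyde may epimerise at C4 under the basic conditions. The fallback changes the order of events and sets out from 16. Dess–Martin oxidation gives (2R,6E)-2,6-dimethyl-4-methylidene-7-trimethylsilylhept-6-enal F5, and methylenation gives trimethyl-[(1E,6R)-2,6-dimethyl-4-methylideneocta-1,7-dienyl]silane F6, so that no peroxide is present during the Wittig step. The cobalt peroxysilylation of step 8 is then run on F6 to partial conversion, relying on faster hydrogen-atom transfer to the 1,1-disubstituted alkene than to the monosubstituted one. The route is rejoined at 19.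

**Step 14.** Zerovalent palladium may cleave the O–O bond reductively, the base may open the ring through the ester enolate, and the C10=C11 double bond may migrate into conjugation with the phenyl ring. The fallback is a palladium-free and base-free coupling that sets out from 22. Tributyl-[(E)-3-phenylprop-1-enyl]stannane F7, made by hydrostannation of 3-phenylprop-1-yne, is coupled with 22 using copper thiophene-2-carboxylate, Cu(O2CC4H3S) (monovalent copper), in N-methylpyrrolidone at 0 °C. The route is rejoined at 24.

## Further compounds

F1 | step 12 | methyl (2E,4R,8E)-4,6,8-trimethyl-6-triethylsilylperoxy-9-trimethylsilylnona-2,8-dienoate (both C6 epimers) | COC(=O)/C=C/[C@H](C)CC(C)(OO[Si](CC)(CC)CC)C/C(C)=C/[Si](C)(C)C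
F2 | step 12 | methyl (2E,4R,6R,8E)-6-hydroperoxy-4,6,8-trimethyl-9-trimethylsilylnona-2,8-dienoate | COC(=O)/C=C/[C@H](C)C[C@@](C)(OO)C/C(C)=C/[Si](C)(C)C
F3 | step 8 | [(1E,4S,6R)-4-hydroperoxy-2,4,6-trimethylocta-1,7-dienyl]trimethylsilane | C=C[C@H](C)C[C@](C)(OO)C/C(C)=C/[Si](C)(C)C
F4 | step 8 | methyl 2-[(3S,4R,6S)-4,6-dimethyl-6-[(E)-2-methyl-3-trimethylsilylprop-2-enyl]-1,2-dioxan-3-yl]acetate | COC(=O)C[C@@H]1OO[C@](C)(C/C(C)=C/[Si](C)(C)C)C[C@H]1C
F5 | step 10 | (2R,6E)-2,6-dimethyl-4-methylidene-7-trimethylsilylhept-6-enal | O=C[C@H](C)CC(=C)C/C(C)=C/[Si](C)(C)C
F6 | step 10 | trimethyl-[(1E,6R)-2,6-dimethyl-4-methylideneocta-1,7-dienyl]silane | C=C[C@H](C)CC(=C)C/C(C)=C/[Si](C)(C)C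
F7 | step 14 | tributyl-[(E)-3-phenylprop-1-enyl]stannane | CCCC[Sn](CCCC)(CCCC)/C=C/Cc1ccccc1
A1 | alternative 1 | 2-[(3S,4R,6R)-6-[(E)-3-iodo-2-methylprop-2-enyl]-4,6-dimethyl-1,2-dioxan-3-yl]acetic acid | OC(=O)C[C@@H]1OO[C@@](C)(C/C(C)=C/I)C[C@H]1C
A2 | alternative 1 | (2R,4R,6E)-7-iodo-2,4,6-trimethyl-4-triethylsilylperoxyhept-6-enal | O=C[C@H](C)C[C@@](C)(OO[Si](CC)(CC)CC)C/C(C)=C/I
A3 | alternative 1 | (4R)-4-[(2R,4R,6E)-7-iodo-4,6-dimethyl-4-triethylsilylperoxyhept-6-en-2-yl]oxetan-2-one | O=C1C[C@@H](O1)[C@H](C)C[C@@](C)(OO[Si](CC)(CC)CC)C/C(C)=C/I
A4 | alternative 2 | tert-butyl-[2-[(3S,4R,6R)-4,6-dimethyl-6-[(2E,4E)-2-methyl-6-phenylhexa-2,4-dienyl]-1,2-dioxan-3-yl]ethoxy]dimethylsilane | CC(C)(C)[Si](C)(C)OCC[C@@H]1OO[C@@](C)(C/C(C)=C/C=C/Cc2ccccc2)C[C@H]1C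
A5 | alternative 2 | (E)-1-[(2S)-2-[(2R,3S)-5-[tert-butyl(dimethyl)silyl]oxy-3-hydroperoxy-2-methylpentyl]-1,2-dimethylcyclopropyl]-4-phenylbut-2-en-1-ol (ring C1 and carbinol carbon left open) | CC(C)(C)[Si](C)(C)OCC[C@H](OO)[C@H](C)C[C@@]1(C)CC1(C)C(O)/C=C/Cc1ccccc1
A6 | alternative 3 | methyl 2-[(3S,4R,6R)-3-hydroxy-6-[(E)-3-iodo-2-methylprop-2-enyl]-4,6-dimethyl-1,2-dioxan-3-yl]acetate | COC(=O)C[C@]1(O)OO[C@@](C)(C/C(C)=C/I)C[C@H]1C
A7 | alternative 3 | methyl 2-[(2R)-1-hydroxy-4-[(E)-3-iodo-2-methylprop-2-enyl]-2,4-dimethylcyclobutyl]acetate (ring C1 and C4 left open) | COC(=O)CC1(O)[C@H](C)CC1(C)C/C(C)=C/I
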